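**Retrosynthetic overview**

1. Ring numbering: O1–O2–C3H(arm)–C4H2–C5H2–C6(OMe)(side chain). The acid is made last by oxidation of a 2-hydroxyethyl arm on C3; before that, the enyne is made by Sonogashira coupling of a pent-4-ynyl chain on C6 with (1E)-1-iodoundeca-1,10-diene (Takai olefination of dec-9-enal).
2. The 1,2-dioxane is cut at C5–C6 and at O2–C3 into three pieces: a lithiated α-methoxy sulfone (C6 with its OMe and the silyl-capped alkynyl chain; PhSO2 is a temporary activating group), 2-[(2S)-oxetan-2-yl]ethyl triflate (C5, C4, C3 and, tied back in a temporary oxetane ring, the two arm carbons), and H2O2 (O1, O2).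
3. Feature that allows this: C6 is a ketone-level carbon bearing OMe and two CH2 groups, so it maps onto doubly alkylated methoxymethyl phenyl sulfone, which reacts first as a carbanion and then, after loss of sulfinate, as an oxocarbenium ion. C6 lies 1,4 to C3 across C5–C4, so a hydroperoxide on C6 reaches C3 through a six-membered transition state, and the oxygen at the end of the C3 arm lets the C3–O bond be stored as an oxetane.
4. Stereochemistry: C3 comes from an (R)-epoxide through the oxetane and is inverted once, in the ring closure; C6 settles by anomeric equilibration of the peroxyketal (OMe axial, both carbon chains equatorial).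
5. Order of ring formation: oxetane (step 5, temporary), then the 1,2-dioxane with opening of the oxetane (step 8).

Key step: step 8

Assumption: compounds 1, 4, 6 and 9 are taken as commercial, and the (3S,6R) isomer (OMe axial at C6, both carbon substituents equatorial) is taken as the thermodynamic minimum of the 3-methoxy-1,2-dioxane.

**Route**

Step 1
Reactants: 1 dec-9-en-1-ol
Product: 2 dec-9-enal
Conditions: TEMPO (cat.), PhI(OAc)2, CH2Cl2, rt
Reagents that add atoms: none
Why: Oxoammonium-mediated alcohol oxidation (TEMPO/PhI(OAc)2) in dry CH2Cl2 should stop at the aldehyde and leave the terminal alkene untouched.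

Step 2
Reactants: 2 dec-9-enal
Product: 3 (1E)-1-iodoundeca-1,10-diene
Conditions: CHI3, CrCl2, dioxane–THF, 0 °C → rt
Reagents that add atoms: iodoform, IC(I)I
Why: Takai olefination, in which the geminal dichromium reagent from CHI3 and CrCl2 adds to the aldehyde and eliminates to give mainly the E vinyl iodide; any minor Z isomer should be removable by chromatography.

Step 3
Reactants: 4 (5-chloropent-1-yn-1-yl)trimethylsilane
Product: 5 (5-iodopent-1-yn-1-yl)trimethylsilane
Conditions: NaI, acetone, reflux
Reagents that add atoms: sodium iodide, [Na+].[I-]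
Why: Finkelstein halide exchange, driven by precipitation of NaCl, should give the primary iodide needed for carbanion alkylation.

Step 4
Reactants: 6 methoxymethyl phenyl sulfone; 5 (5-iodopent-1-yn-1-yl)trimethylsilane
Product: 8 trimethyl[6-methoxy-6-(phenylsulfonyl)hex-1-yn-1-yl]silane (racemic), via lithiated sulfone 7 (not isolated)
Conditions: n-BuLi, THF, −78 °C; then 5, DMPU, −78 → −20 °C
Reagents that add atoms: none
Why: SN2 alkylation of a sulfone-stabilised α-alkoxy carbanion (an acyl anion equivalent) with a primary iodide; the new stereocentre is formed racemic and is of no consequence because it becomes planar again in step 8.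

Step 5
Reactants: 9 (2R)-2-[2-(benzyloxy)ethyl]oxirane
Product: 10 (2S)-2-[2-(benzyloxy)ethyl]oxetane
Conditions: Me3S(O)I, KOtBu, t-BuOH, 50 °C
Reagents that add atoms: trimethylsulfoxonium iodide, C[S+](C)(C)=O.[I-]
Why: Corey–Chaykovsky-type ring expansion, in which dimethylsulfoxonium methylide opens the epoxide at its CH2 terminus and the γ-alkoxide then displaces DMSO (4-exo-tet), so the C–O stereocentre is untouched (the descriptor changes from R to S only through the priority rules).

Step 6
Reactants: 10 (2S)-2-[2-(benzyloxy)ethyl]oxetane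
Product: 11 2-[(2R)-oxetan-2-yl]ethan-1-ol
Conditions: H2 (1 atm), Pd/C, EtOAc, rt
Reagents that add atoms: none
Why: Catalytic hydrogenolysis of the benzyl ether should not open the oxetane and does not involve the stereocentre (descriptor R by priority change only).

Step 7
Reactants: 11 2-[(2R)-oxetan-2-yl]ethan-1-ol
Product: 12 2-[(2S)-oxetan-2-yl]ethyl trifluoromethanesulfonate
Conditions: Tf2O, 2,6-lutidine, CH2Cl2, −78 °C; used at once as a cold solution
Reagents that add atoms: trifluoromethanesulfonic anhydride, O=S(=O)(OS(=O)(=O)C(F)(F)F)C(F)(F)F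
Why: O-Sulfonylation of a primary alcohol at low temperature should give the triflate, which is kept cold and dilute so that it cannot alkylate the oxetane oxygen of a second molecule.

Step 8
Reactants: 8 trimethyl[6-methoxy-6-(phenylsulfonyl)hex-1-yn-1-yl]silane; 12 2-[(2S)-oxetan-2-yl]ethyl trifluoromethanesulfonate
Product: 16 2-[(3S,6R)-6-methoxy-6-[5-(trimethylsilyl)pent-4-yn-1-yl]-1,2-dioxan-3-yl]ethan-1-ol, via lithiated sulfone 13 (not isolated), via tertiary sulfone 14 (not isolated), via hydroperoxy ketal 15 (not isolated)
Conditions: n-BuLi, THF, −78 °C; 12 (in CH2Cl2), −78 → −40 °C; then H2O2 (anhydrous, in Et2O), Sc(OTf)3, CH2Cl2, −40 → 0 °C; then MeOH, 0 °C → rt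
Reagents that add atoms: hydrogen peroxide, OO; methanol, CO
Why: Proposed new method: lithiated sulfone 13 is alkylated by the primary triflate 12 (SN2; this makes the C5–C6 bond), the tertiary α-methoxy sulfone 14 then ionises under Sc(OTf)3 with loss of benzenesulfinate to a methoxy-oxocarbenium ion at C6, H2O2 adds to give the α-methoxy hydroperoxide 15, and its terminal oxygen opens the Lewis acid-activated oxetane at the substituted carbon (this makes the O2–C3 bond and releases the hydroxyethyl arm). The closest known reaction types are the alkylation of lithiated α-alkoxy sulfones followed by Lewis acid exchange of the sulfonyl group for an oxygen nucleophile through the oxocarbenium ion (as used for spiroketals), the acid-catalysed formation of α-methoxy hydroperoxides from enol ethers or ketones and H2O2, and the Lewis acid-promoted cyclisation of hydroperoxy ketals onto oxetanes; what is new is the interception of the sulfone-derived cation by H2O2 and the running of all three events in one flask, which is reasonable because 14 is too labile to store and the by-products of the alkylation (LiOTf, butane) do not interfere with peroxide chemistry. The 1,2-dioxane closes in the 6-exo-tet mode at C3, whereas attack at the oxetane CH2 would need an eight-membered transition state. C3 is set by inversion in this SN2 opening, so the (R)-oxetane carbon of 15 becomes (3S); C6 is set under thermodynamic control, because reversible loss and return of methoxide at the peroxyketal carbon (MeOH, Sc(OTf)3) should let both C6 epimers drain into the chair with OMe axial (anomeric effect toward O1) and both carbon chains equatorial, which is the (6R) isomer. The step needs the hydroperoxide oxygen, and not the oxetane oxygen, the sulfinate or a second molecule of H2O2, to become bonded to C3, and it needs the C6 cation to be trapped by oxygen and not by the alkyne: the high nucleophilicity of the OOH group combined with the six-membered transition state, the reversibility of every addition to the C6 cation, the oxidation of the sulfinate by excess peroxide and the silyl cap that makes the alkyne a poor π-nucleophile are expected to secure this.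

Step 9
Reactants: 16 2-[(3S,6R)-6-methoxy-6-[5-(trimethylsilyl)pent-4-yn-1-yl]-1,2-dioxan-3-yl]ethan-1-ol
Product: 17 2-[(3S,6R)-6-methoxy-6-(pent-4-yn-1-yl)-1,2-dioxan-3-yl]ethan-1-ol
Conditions: K2CO3, MeOH, rt
Reagents that add atoms: none
Why: Base-catalysed methanolysis of the alkynyl–silicon bond (protodesilylation) should leave the dialkyl peroxide, the ketal, the alcohol and both stereocentres untouched.

Step 10
Reactants: 17 2-[(3S,6R)-6-methoxy-6-(pent-4-yn-1-yl)-1,2-dioxan-3-yl]ethan-1-ol; 3 (1E)-1-iodoundeca-1,10-diene
Product: 18 2-[(3S,6R)-6-[(6E)-hexadeca-6,15-dien-4-yn-1-yl]-6-methoxy-1,2-dioxan-3-yl]ethan-1-ol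
Conditions: PdCl2(PPh3)2 (cat.), CuI (cat.), Et3N, THF, rt
Reagents that add atoms: none
Why: Sonogashira coupling of a terminal alkyne with a vinyl iodide proceeds at room temperature with retention of the E geometry, and a dialkyl peroxyketal of this kind is expected to tolerate zerovalent palladium and the copper acetylide under these conditions.

Step 11
Reactants: 18 2-[(3S,6R)-6-[(6E)-hexadeca-6,15-dien-4-yn-1-yl]-6-methoxy-1,2-dioxan-3-yl]ethan-1-ol
Product: 20 2-[(3S,6R)-6-[(6E)-hexadeca-6,15-dien-4-yn-1-yl]-6-methoxy-1,2-dioxan-3-yl]acetic acid, via peroxy aldehyde 19 (not isolated)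
Conditions: TEMPO (cat.), PhI(OAc)2, MeCN–H2O, 0 °C → rt
Reagents that add atoms: water, O
Why: Oxoammonium-mediated oxidation in aqueous MeCN (TEMPO/PhI(OAc)2) should take the primary alcohol through the hydrate of aldehyde 19 to the carboxylic acid under nearly neutral conditions that spare the peroxide, the ketal, the enyne, the terminal alkene and both stereocentres.

**Compound list**

1 | dec-9-en-1-ol | C=CCCCCCCCCO | starting material
2 | dec-9-enal | C=CCCCCCCCC=O | intermediate
3 | (1E)-1-iodoundeca-1,10-diene | C=CCCCCCCC/C=C/I | intermediate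
4 | (5-chloropent-1-yn-1-yl)trimethylsilane | C[Si](C)(C)C#CCCCCl | starting material
5 | (5-iodopent-1-yn-1-yl)trimethylsilane | C[Si](C)(C)C#CCCCI | intermediate
6 | methoxymethyl phenyl sulfone | COCS(=O)(=O)c1ccccc1 | starting material
7 | lithio(methoxy)methyl phenyl sulfone | [Li]C(OC)S(=O)(=O)c1ccccc1 | intermediate
8 | trimethyl[6-methoxy-6-(phenylsulfonyl)hex-1-yn-1-yl]silane (racemic) | C[Si](C)(C)C#CCCCC(OC)S(=O)(=O)c1ccccc1 | intermediate
9 | (2R)-2-[2-(benzyloxy)ethyl]oxirane | c1ccccc1COCC[C@@H]1CO1 | starting material
10 | (2S)-2-[2-(benzyloxy)ethyl]oxetane | c1ccccc1COCC[C@@H]1CCO1 | intermediate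
11 | 2-[(2R)-oxetan-2-yl]ethan-1-ol | OCC[C@@H]1CCO1 | intermediate
12 | 2-[(2S)-oxetan-2-yl]ethyl trifluoromethanesulfonate | O=S(=O)(OCC[C@@H]1CCO1)C(F)(F)F | intermediate
13 | [6-lithio-6-methoxy-6-(phenylsulfonyl)hex-1-yn-1-yl]trimethylsilane | C[Si](C)(C)C#CCCCC([Li])(OC)S(=O)(=O)c1ccccc1 | intermediate
14 | trimethyl{6-methoxy-8-[(2R)-oxetan-2-yl]-6-(phenylsulfonyl)oct-1-yn-1-yl}silane (both C6 epimers) | C[Si](C)(C)C#CCCCC(OC)(CC[C@@H]1CCO1)S(=O)(=O)c1ccccc1 | intermediate
15 | {6-hydroperoxy-6-methoxy-8-[(2R)-oxetan-2-yl]oct-1-yn-1-yl}trimethylsilane (both C6 epimers) | C[Si](C)(C)C#CCCCC(OC)(OO)CC[C@@H]1CCO1 | intermediate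
16 | 2-[(3S,6R)-6-methoxy-6-[5-(trimethylsilyl)pent-4-yn-1-yl]-1,2-dioxan-3-yl]ethan-1-ol | C[Si](C)(C)C#CCCC[C@]1(OC)CC[C@@H](CCO)OO1 | intermediate
17 | 2-[(3S,6R)-6-methoxy-6-(pent-4-yn-1-yl)-1,2-dioxan-3-yl]ethan-1-ol | C#CCCC[C@]1(OC)CC[C@@H](CCO)OO1 | intermediate
18 | 2-[(3S,6R)-6-[(6E)-hexadeca-6,15-dien-4-yn-1-yl]-6-methoxy-1,2-dioxan-3-yl]ethan-1-ol | C=CCCCCCCC/C=C/C#CCCC[C@]1(OC)CC[C@@H](CCO)OO1 | intermediate
19 | 2-[(3S,6R)-6-[(6E)-hexadeca-6,15-dien-4-yn-1-yl]-6-methoxy-1,2-dioxan-3-yl]acetaldehyde | C=CCCCCCCC/C=C/C#CCCC[C@]1(OC)CC[C@@H](CC=O)OO1 | intermediate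
20 | 2-[(3S,6R)-6-[(6E)-hexadeca-6,15-dien-4-yn-1-yl]-6-methoxy-1,2-dioxan-3-yl]acetic acid | C=CCCCCCCC/C=C/C#CCCC[C@]1(OC)CC[C@@H](CC(=O)O)OO1 | target

**Step count and risks**

Total step count: 11. Longest linear sequence: 7 steps (steps 5, 6, 7, 8, 9, 10, 11).

Steps most likely to fail:

Step 8 (bears the label). The C6 cation may be captured by the oxetane oxygen (a five-membered oxonium ion that then opens to a 2-methoxytetrahydrofuran), excess H2O2 may open the oxetane intermolecularly, or the triflate may decompose before it is alkylated. The fallback uses known reaction types only, sets out from 8 and 11 and returns at 16. Alcohol 11 is converted with I2, PPh3 and imidazole into (2S)-2-(2-iodoethyl)oxetane F1. Lithiated 8 is alkylated with F1 in THF–DMPU, and dilute aqueous acid on work-up hydrolyses the α-methoxy sulfone 14 to the ketone 1-[(2R)-oxetan-2-yl]-8-(trimethylsilyl)oct-7-yn-3-one F2, which is isolated. F2 is converted with urea–hydrogen peroxide and catalytic Sc(OTf)3 in MeOH at 0 °C into hydroperoxy ketal 15, which is freed from excess H2O2 by extraction. It is then cyclised on its own with a catalytic Lewis acid in CH2Cl2, followed by the MeOH equilibration, to give 16.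

Step 5. Ring expansion may be slow or incomplete, or the oxetane may react further with the ylide. The fallback sets out from 9 and returns at 10. CuI-catalysed opening of 9 with CH2=CHMgBr at the CH2 terminus gives (3S)-1-(benzyloxy)hex-5-en-3-ol F3. Ozonolysis with NaBH4 work-up gives (3S)-5-(benzyloxy)pentane-1,3-diol F4. Selective sulfonylation of the primary hydroxyl (TsCl, Et3N, cat. Bu2SnO) gives (3R)-5-(benzyloxy)-3-hydroxypentyl 4-methylbenzenesulfonate F5. KOtBu in THF then closes the oxetane by intramolecular Williamson etherification at the primary carbon, which leaves the stereocentre untouched, to give 10.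

Step 11. The oxidant may attack the conjugated enyne, or the β-peroxy aldehyde 19 may be lost by β-elimination, at the most advanced intermediate. The fallback sets out from 17 and returns at 20 by reversing the order of the last two operations. Compound 17, which carries only the terminal alkyne, is oxidised with TEMPO/PhI(OAc)2 in MeCN–H2O to 2-[(3S,6R)-6-methoxy-6-(pent-4-yn-1-yl)-1,2-dioxan-3-yl]acetic acid F6. F6 is then coupled with 3 under the Sonogashira conditions of step 10, with one extra equivalent of Et3N for the acid, to give 20 directly.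

**Further compounds**

F1 | step 8 | (2S)-2-(2-iodoethyl)oxetane | ICC[C@@H]1CCO1
F2 | step 8 | 1-[(2R)-oxetan-2-yl]-8-(trimethylsilyl)oct-7-yn-3-one | C[Si](C)(C)C#CCCCC(=O)CC[C@@H]1CCO1
F3 | step 5 | (3S)-1-(benzyloxy)hex-5-en-3-ol | c1ccccc1COCC[C@@H](O)CC=C
F4 | step 5 | (3S)-5-(benzyloxy)pentane-1,3-diol | c1ccccc1COCC[C@@H](O)CCO
F5 | step 5 | (3R)-5-(benzyloxy)-3-hydroxypentyl 4-methylbenzenesulfonate | c1ccccc1COCC[C@@H](O)CCOS(=O)(=O)c1ccc(C)cc1
F6 | step 11 | 2-[(3S,6R)-6-methoxy-6-(pent-4-yn-1-yl)-1,2-dioxan-3-yl]acetic acid | C#CCCC[C@]1(OC)CC[C@@H](CC(=O)O)OO1
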